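**Plan**
- Cuts: (a) the carbinol C–alkenyl C bond, giving aldehyde 7 and (E)-alkenyl iodide 18. (b) In 7, the ring bonds C4–C5 and C1–C2 together, giving prenal 4 and the C5 silyl dienyl ether 3. (c) In 18, C1–CH3, C2–Br, the side-chain CH3/I pair and the two Diels–Alder bonds of the ring.
- Enabling feature: in the dimethyl-methylidene-cyclohexene ring, O=C–C1–C2(Me2)–C3=C4 is a γ,δ-unsaturated carbonyl unit (Claisen retron) and C5–C6(=CH2)–C1 is a 2-methylidenepropane-1,3-diyl unit. The ring is therefore prenal (C4, C3, C2, two CH3) laid across an isoprenoid C5 unit. The prenal oxygen serves as an atom of a temporary dihydropyran ring and ends as the formyl, later carbinol, oxygen.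
- Forward: the left ring takes two steps (coupling to 3, then one-flask hetero-Diels–Alder / 1,4-elimination / ring-contracting Claisen). The right ring is built by a Diels–Alder reaction, then alkyne, iodoalkene, bromoketone and methyl carbinol. The halves are joined last by Nozaki–Hiyama–Kishi coupling.
- Stereochemistry: ring C1 comes from the catalyst-set pyran centre by 1,3-chirality transfer, and the carbinol C from Felkin–Anh addition to 7. Right-ring C4 comes from the asymmetric Diels–Alder reaction, C2(Br) from axial protonation relative to C4, and C1 from addition anti to Br. The E-alkene comes from syn-carboalumination.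

Key step: step 2

Assumption: the catalyst antipode named in step 2 is the one expected to expose the Si face of 4; step 4 is written for whichever catalyst antipode gives (S)-11. Both antipodes of each are accessible, so a reversed sense of induction in step 2 would be met by the mirror-image catalyst.

**Step 1**
Reactants: 1 (2-bromoprop-2-en-1-yl)trimethylsilane; 2 2-[(E)-2-ethoxyethenyl]-4,4,5,5-tetramethyl-1,3,2-dioxaborolane
Product: 3 [(3E)-4-ethoxy-2-methylidenebut-3-en-1-yl]trimethylsilane
Conditions: Pd(dppf)Cl2 (3 mol %), K3PO4, THF/H2O, 50 °C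
Reagents that add atoms: none
Why: Suzuki–Miyaura coupling of an alkenyl bromide with an alkenylboronate keeps the E geometry, and the mild aqueous base should leave allylsilane and enol ether untouched.

**Step 2**
Reactants: 3 [(3E)-4-ethoxy-2-methylidenebut-3-en-1-yl]trimethylsilane; 4 3-methylbut-2-enal (prenal)
Product: 7 (1R)-2,2-dimethyl-6-methylidenecyclohex-3-ene-1-carbaldehyde, via cycloadduct 5 (not isolated), via dienol ether 6 (not isolated)
Conditions: Cr(III)Cl complex of the (1S,2R)-1-aminoindan-2-ol / 3-(1-adamantyl)-5-methylsalicylaldehyde Schiff base (5 mol %), 4 Å MS, neat, rt; PhMe, TMSOTf (5 mol %), −40 °C, then Et3N; filtration through basic Al2O3; PhMe, BHT, 170 °C, sealed tube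
Reagents that add atoms: none
Why: Proposed new method: three known elementary events are chained in one flask, so that prenal (C4, C3, C2 and both methyls of the ring) and the C5 dienyl ether 3 (C5, C6, =CH2, C1, CHO) are joined twice. (i) Endo hetero-Diels–Alder addition of the Lewis-acid-bound C=O to the 1-alkoxydiene (closest known type: Cr(III)-catalysed hetero-Diels–Alder reactions of 1-alkoxydienes with aldehydes) bonds the =CH2 terminus of 3, made more nucleophilic by the β-silyl group, to the Si face of the formyl carbon (ring bond C4–C5) and the carbonyl O to the acetal carbon, closing the temporary dihydropyran by [4+2] cycloaddition. (ii) TMSOTf ionises the allylic acetal as in a Ferrier reaction and the cation loses the δ-silyl group (vinylogous Peterson 1,4-elimination of Me3SiOEt, TMSOTf regenerated), so the new double bond can only become the exocyclic methylene and never a ring double bond. (iii) 6 is a cyclic allyl vinyl ether and should rearrange like the known 2-vinyl-3,4-dihydro-2H-pyrans by a concerted [3,3] shift through a boat transition state, in which pyran C5 bonds to the CMe2 terminus (ring bond C1–C2, quaternary carbon) while O–C2 breaks, so that the carbocycle is closed by a six-centre sigmatropic ring contraction, the cis C3=C4 bond appears in place and the tether oxygen becomes the formyl oxygen. C1 is the only new stereocentre that remains: the isobutenyl group can reach only the face of the enol ether on which it stands, so the catalyst-set (S) centre of 6 is transferred suprafacially and itself destroyed, giving (R)-7. Needed selectivities are C=O over C=C of prenal (secured by the β,β-dimethyl substitution), bonding at pyran C5 rather than at the methylene terminus (a suprafacial [3,5] shift is thermally forbidden) and no Diels–Alder dimerisation of 6 (its diene is locked s-trans).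

**Step 3**
Reactants: 8 but-3-en-2-one
Product: 9 (buta-1,3-dien-2-yloxy)triisopropylsilane
Conditions: TIPSOTf, Et3N, CH2Cl2, 0 °C
Reagents that add atoms: triisopropylsilyl triflate, CC(C)[Si](C(C)C)(C(C)C)OS(=O)(=O)C(F)(F)F
Why: Soft enolisation and O-silylation of the only enolisable side gives the 2-silyloxydiene, and the bulky silyl group makes the later enol ether robust.

**Step 4**
Reactants: 9 (buta-1,3-dien-2-yloxy)triisopropylsilane; 10 prop-2-enal
Product: 11 (1S)-4-[(triisopropylsilyl)oxy]cyclohex-3-ene-1-carbaldehyde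
Conditions: the appropriate enantiomer of the α,α-diphenylprolinol-derived B-o-tolyl oxazaborolidine·HNTf2 (10 mol %), CH2Cl2, −78 °C
Reagents that add atoms: none
Why: In this enantioselective Diels–Alder reaction the 2-silyloxy group directs the "para" orientation, the chiral Lewis acid shields one face of the bound enal to set C1 as S, and the position of the enol ether double bond fixes where bromine will enter.

**Step 5**
Reactants: 11 (1S)-4-[(triisopropylsilyl)oxy]cyclohex-3-ene-1-carbaldehyde
Product: 12 {[(4S)-4-ethynylcyclohex-1-en-1-yl]oxy}triisopropylsilane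
Conditions: dimethyl (1-diazo-2-oxopropyl)phosphonate, K2CO3, MeOH, 0 °C → rt
Reagents that add atoms: Ohira–Bestmann reagent, COP(=O)(OC)C(=[N+]=[N-])C(C)=O
Why: Seyferth–Gilbert homologation under carbonate conditions turns CHO into C≡CH and should spare both the TIPS enol ether and the α-stereocentre.

**Step 6**
Reactants: 12 {[(4S)-4-ethynylcyclohex-1-en-1-yl]oxy}triisopropylsilane
Product: 14 ({(4S)-4-[(1E)-1-iodoprop-1-en-2-yl]cyclohex-1-en-1-yl}oxy)triisopropylsilane, via alkenylalane 13 (not isolated)
Conditions: Me3Al, Cp2ZrCl2 (20 mol %), CH2Cl2, 0 °C → rt; I2, THF, −30 °C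
Reagents that add atoms: trimethylaluminium, C[Al](C)C; iodine, II
Why: Negishi Zr-catalysed syn-carboalumination places CH3 on the internal and Al on the terminal alkyne carbon, and iodinolysis with retention gives the E-iodide faster than I2 attacks the hindered enol ether.

**Step 7**
Reactants: 14 ({(4S)-4-[(1E)-1-iodoprop-1-en-2-yl]cyclohex-1-en-1-yl}oxy)triisopropylsilane
Product: 15 (2R,4S)-2-bromo-4-[(1E)-1-iodoprop-1-en-2-yl]cyclohexan-1-one
Conditions: NBS, NaHCO3, THF, −78 → 0 °C
Reagents that add atoms: N-bromosuccinimide, O=C1CCC(=O)N1Br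
Why: Electrophilic bromination of the silyl enol ether is regiospecific at C2 and should go mainly by axial attack (Br trans to the side chain), a configuration that is reset in step 8.

**Step 8**
Reactants: 15 (2R,4S)-2-bromo-4-[(1E)-1-iodoprop-1-en-2-yl]cyclohexan-1-one
Product: 17 (2S,4S)-2-bromo-4-[(1E)-1-iodoprop-1-en-2-yl]cyclohexan-1-one, via lithium bromoenolate 16 (not isolated)
Conditions: LiHMDS (0.95 equiv), THF, −78 → −40 °C; inverse quench into AcOH/THF, −78 °C
Reagents that add atoms: none
Why: Equilibrating deprotonation gives the more stabilised bromo-enolate, and kinetic protonation of a cyclohexanone enolate is axial (stereoelectronic control), which leaves Br equatorial and cis to the equatorial C4 side chain.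

**Step 9**
Reactants: 17 (2S,4S)-2-bromo-4-[(1E)-1-iodoprop-1-en-2-yl]cyclohexan-1-one
Product: 18 (1R,2S,4S)-2-bromo-4-[(1E)-1-iodoprop-1-en-2-yl]-1-methylcyclohexan-1-ol
Conditions: MeMgBr, LaCl3·2LiCl (30 mol %), THF, −78 °C; then H2O
Reagents that add atoms: methylmagnesium bromide, C[Mg]Br
Why: Grignard 1,2-addition to an α-haloketone takes place anti to the C–Br bond (polar Felkin–Anh/Cornforth control, here also the equatorial trajectory), giving equatorial CH3 and an axial OH syn to Br.

**Step 10**
Reactants: 7 (1R)-2,2-dimethyl-6-methylidenecyclohex-3-ene-1-carbaldehyde; 18 (1R,2S,4S)-2-bromo-4-[(1E)-1-iodoprop-1-en-2-yl]-1-methylcyclohexan-1-ol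
Product: 19 (1R,2S,4S)-2-bromo-4-{(2E,4R)-4-[(1R)-2,2-dimethyl-6-methylidenecyclohex-3-en-1-yl]-4-hydroxybut-2-en-2-yl}-1-methylcyclohexan-1-ol (target)
Conditions: CrCl2 (4 equiv), NiCl2 (1 mol %), DMSO/THF, rt; H2O work-up
Reagents that add atoms: none
Why: The Nozaki–Hiyama–Kishi reaction activates only the alkenyl iodide (free OH, secondary bromide and the base-sensitive aldehyde are tolerated, alkene geometry is kept), and Felkin–Anh attack anti to the CMe2 carbon on the Re face of 7 should give the (R)-carbinol.

**Compound list**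
1 | (2-bromoprop-2-en-1-yl)trimethylsilane | C=C(Br)C[Si](C)(C)C | starting material
2 | 2-[(E)-2-ethoxyethenyl]-4,4,5,5-tetramethyl-1,3,2-dioxaborolane | CCO/C=C/B1OC(C)(C)C(C)(C)O1 | starting material
3 | [(3E)-4-ethoxy-2-methylidenebut-3-en-1-yl]trimethylsilane | CCO/C=C/C(=C)C[Si](C)(C)C | intermediate
4 | 3-methylbut-2-enal | CC(C)=CC=O | starting material
5 | (2R,6S)-2-ethoxy-6-(2-methylprop-1-en-1-yl)-4-[(trimethylsilyl)methyl]-5,6-dihydro-2H-pyran | CCO[C@H]1C=C(C[Si](C)(C)C)C[C@@H](C=C(C)C)O1 | intermediate
6 | (2S)-4-methylidene-2-(2-methylprop-1-en-1-yl)-3,4-dihydro-2H-pyran | C=C1C[C@@H](C=C(C)C)OC=C1 | intermediate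
7 | (1R)-2,2-dimethyl-6-methylidenecyclohex-3-ene-1-carbaldehyde | C=C1CC=CC(C)(C)[C@@H]1C=O | intermediate
8 | but-3-en-2-one | CC(=O)C=C | starting material
9 | (buta-1,3-dien-2-yloxy)triisopropylsilane | C=CC(=C)O[Si](C(C)C)(C(C)C)C(C)C | intermediate
10 | prop-2-enal | C=CC=O | starting material
11 | (1S)-4-[(triisopropylsilyl)oxy]cyclohex-3-ene-1-carbaldehyde | O=C[C@H]1CCC(O[Si](C(C)C)(C(C)C)C(C)C)=CC1 | intermediate
12 | {[(4S)-4-ethynylcyclohex-1-en-1-yl]oxy}triisopropylsilane | C#C[C@H]1CCC(O[Si](C(C)C)(C(C)C)C(C)C)=CC1 | intermediate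
13 | dimethyl[(1E)-2-{(1S)-4-[(triisopropylsilyl)oxy]cyclohex-3-en-1-yl}prop-1-en-1-yl]alane | C[Al](C)/C=C(\C)[C@H]1CCC(O[Si](C(C)C)(C(C)C)C(C)C)=CC1 | intermediate
14 | ({(4S)-4-[(1E)-1-iodoprop-1-en-2-yl]cyclohex-1-en-1-yl}oxy)triisopropylsilane | I/C=C(\C)[C@H]1CCC(O[Si](C(C)C)(C(C)C)C(C)C)=CC1 | intermediate
15 | (2R,4S)-2-bromo-4-[(1E)-1-iodoprop-1-en-2-yl]cyclohexan-1-one | I/C=C(\C)[C@H]1CCC(=O)[C@H](Br)C1 | intermediate
16 | lithium (4S)-2-bromo-4-[(1E)-1-iodoprop-1-en-2-yl]cyclohex-1-en-1-olate | I/C=C(\C)[C@H]1CCC([O-])=C(Br)C1.[Li+] | intermediate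
17 | (2S,4S)-2-bromo-4-[(1E)-1-iodoprop-1-en-2-yl]cyclohexan-1-one | I/C=C(\C)[C@H]1CCC(=O)[C@@H](Br)C1 | intermediate
18 | (1R,2S,4S)-2-bromo-4-[(1E)-1-iodoprop-1-en-2-yl]-1-methylcyclohexan-1-ol | I/C=C(\C)[C@H]1CC[C@@](C)(O)[C@@H](Br)C1 | intermediate
19 | (1R,2S,4S)-2-bromo-4-{(2E,4R)-4-[(1R)-2,2-dimethyl-6-methylidenecyclohex-3-en-1-yl]-4-hydroxybut-2-en-2-yl}-1-methylcyclohexan-1-ol | C=C1CC=CC(C)(C)[C@@H]1[C@H](O)/C=C(\C)[C@H]1CC[C@@](C)(O)[C@@H](Br)C1 | target

Total step count: 10. Longest linear sequence: 8 (steps 3–10).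

**Steps most likely to fail**

**Step 2.** The cycloaddition to a conjugated, β,β-disubstituted enal may be slow or poorly face-selective. Traces of acid may move the exocyclic double bond into the ring or ionise the allylic C–O bond, with loss of enantiopurity. The rearrangement may need a temperature at which the β,γ-unsaturated aldehyde conjugates.

The fallback uses known chemistry, sets out from 4 and returns at 7. It makes the two ring bonds in separate steps at the ester oxidation level.
- tert-Butyl(dimethyl)[(3-methylbut-3-en-1-yl)oxy]silane is metallated (n-BuLi/KOt-Bu) and borylated with i-PrOBpin to allylboronate F1.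
- (S)-TRIP-catalysed allylboration of 4 gives homoallylic alcohol F2, and TBAF gives diol F3.
- TEMPO/PhI(OAc)2 oxidises the primary alcohol and closes δ-lactone F4.
- KHMDS/TBSCl gives silyl ketene acetal F5. In toluene at 110 °C this undergoes the Ireland–Claisen ring contraction to silyl ester F6, which is hydrolysed on work-up to acid F7.
- LiAlH4 gives alcohol F8, and Dess–Martin oxidation gives 7.

**Step 8.** Deprotonation may occur on the unbrominated side, protonation may show poor facial selectivity, or the equatorial bromide may re-equilibrate.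

The fallback sets out from 14 and returns at 17. It replaces the protonation by a stereospecific substitution.
- Bis(4-nitrobenzenesulfonyl) peroxide attacks the enol ether carbon axially to give trans-α-nosyloxy ketone F9.
- One equivalent of Bu4NBr then displaces the sulfonate by SN2 inversion to give the cis-bromoketone 17.

**Step 10.** Addition to 7 may show poor facial selectivity, giving a mixture of carbinol epimers.

The fallback sets out from 19 (as the epimer mixture) and returns at 19. It moves the stereocontrol from C–C to C–H bond formation.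
- Buffered Dess–Martin oxidation gives dienone F10.
- Corey–Bakshi–Shibata reduction follows, with Me-oxazaborolidine of the appropriate hand and catecholborane at −78 °C. The bulky ring carbon acts as the large group and the slim alkenyl CH as the small one, so the choice of catalyst enantiomer should secure the (R)-carbinol.

**Further compounds**
F1 | step 2 | 2-(2-{2-[(tert-butyldimethylsilyl)oxy]ethyl}prop-2-en-1-yl)-4,4,5,5-tetramethyl-1,3,2-dioxaborolane | C=C(CCO[Si](C)(C)C(C)(C)C)CB1OC(C)(C)C(C)(C)O1
F2 | step 2 | (4S)-8-[(tert-butyldimethylsilyl)oxy]-2-methyl-6-methylideneoct-2-en-4-ol | CC(C)=C[C@@H](O)CC(=C)CCO[Si](C)(C)C(C)(C)C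
F3 | step 2 | (5S)-7-methyl-3-methylideneoct-6-ene-1,5-diol | CC(C)=C[C@@H](O)CC(=C)CCO
F4 | step 2 | (6S)-4-methylidene-6-(2-methylprop-1-en-1-yl)oxan-2-one | C=C1CC(=O)O[C@H](C=C(C)C)C1
F5 | step 2 | tert-butyl(dimethyl){[(2S)-4-methylidene-2-(2-methylprop-1-en-1-yl)-3,4-dihydro-2H-pyran-6-yl]oxy}silane | C=C1C[C@@H](C=C(C)C)OC(O[Si](C)(C)C(C)(C)C)=C1
F6 | step 2 | tert-butyldimethylsilyl (1R)-2,2-dimethyl-6-methylidenecyclohex-3-ene-1-carboxylate | C=C1CC=CC(C)(C)[C@@H]1C(=O)O[Si](C)(C)C(C)(C)C
F7 | step 2 | (1R)-2,2-dimethyl-6-methylidenecyclohex-3-ene-1-carboxylic acid | C=C1CC=CC(C)(C)[C@@H]1C(=O)O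
F8 | step 2 | [(1R)-2,2-dimethyl-6-methylidenecyclohex-3-en-1-yl]methanol | C=C1CC=CC(C)(C)[C@@H]1CO
F9 | step 8 | (1R,5S)-5-[(1E)-1-iodoprop-1-en-2-yl]-2-oxocyclohexyl 4-nitrobenzenesulfonate | I/C=C(\C)[C@H]1CCC(=O)[C@H](OS(=O)(=O)c2ccc(cc2)[N+](=O)[O-])C1
F10 | step 10 | (2E)-3-[(1S,3S,4R)-3-bromo-4-hydroxy-4-methylcyclohexyl]-1-[(1R)-2,2-dimethyl-6-methylidenecyclohex-3-en-1-yl]but-2-en-1-one | C=C1CC=CC(C)(C)[C@@H]1C(=O)/C=C(\C)[C@H]1CC[C@@](C)(O)[C@@H](Br)C1
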